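## The problem

Compound 15 is a twofold-symmetric biphenyl in which two 3-(4-hydroxy-3-methoxyphenyl)propanoic acid units are joined through the ring carbons ortho to their hydroxyl groups. It has no stereocentre and, with a single ortho substituent beside the biaryl bond on each ring, no configurationally stable axis, so the task is one of connectivity alone. Numbered from the biaryl carbon C1, each ring carries hydroxyl at C2, methoxy at C3 and a 2-carboxyethyl chain at C5, and the biaryl bond lies between two phenols. The sensitive groups are the two guaiacol-type phenols, which oxidise readily to quinone methides and C–O-coupled oligomers, whereas the two aliphatic acids are robust and are best carried as esters until late. A route that decorates a finished biphenol must therefore install two three-carbon acid chains para to the hydroxyls without an oxidant touching these electron-rich rings. The rings can instead be built, because the sequence C2 (OH), C3 (OMe), C4 (H), C5 (chain) matches the ring oxygen with C5, then C4 (OMe), C3 and C2 (alkyl) of a 4-methoxy-2-alkylfuran. The remaining ring carbons C1 and C6 can then come from one triple bond of a conjugated diyne whose central single bond is already the C1–C1' bond.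

## Retrosynthesis

**15 from 14.** The two phenolic O–H bonds are traced back to O–benzyl bonds. The phenols must stay masked through ester cleavage and decarboxylation. A benzyl ether is preferred to a methyl ether, which could not be told apart from the native methoxy groups, and to a silyl ether, which would not survive hot hydroxide. Compound 14 is no simpler in skeleton, but the forward step asks only for hydrogenolysis in a molecule with nothing else reducible.

**14 from 13.** The C6–H and C6'–H bonds are traced back to C6–CO2H and C6'–CO2H bonds. These carboxyl groups are what remains of the esters that activate the ring-forming step. Each sits between the biaryl bond and the chain, so 13 is a 2,6-disubstituted benzoic acid twice over, the class that decarboxylates most easily under metal catalysis. The forward step must tell aryl from aliphatic carboxyl groups, and extrusion through an aryl–metal species does that.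

**13 from 12.** The four carboxylic acids of 13 are traced back to the four methyl esters of 12. This changes nothing in the skeleton. The forward hydrolysis must reach two hindered ring esters without a Dieckmann closure between chain and ring esters.

**12 from 11.** The two O–benzyl bonds are cut to give biphenol 11. The benzylation is not optional: in a free 2'-hydroxybiphenyl-2-carboxylic acid the hydroxyl of one ring closes a six-membered lactone onto the carboxyl of the other on acidification, and a lactone cannot be decarboxylated. The order is therefore protect, hydrolyse, decarboxylate.

**11 from 6 and 8 (key disconnection).** In each ring the bonds C1–C2 and C5–C6 are cut and the C2 hydroxyl is reconnected to C5 as a bridging ether. This leads through the bis(7-oxanorbornadiene) 10 and the mono-adduct 9 back to two molecules of furan 6 and the diyne diester 8. The neighbouring option, oxidative or reductive coupling of two finished arenes, forms only the biaryl bond and leaves each ring to be made separately. The cycloaddition cut fixes every substituent position of both rings through the choice of two small partners and needs no oxidant near a phenol. The precursors drop to a nine-carbon furan and an eight-carbon diyne. The forward reaction must deliver one regiochemistry twice, bring both triple bonds to react, and open each oxygen bridge toward the carbon next to the methoxy group.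

**8 from 7.** The central Csp–Csp bond of 8 is cut to two molecules of methyl propiolate 7. Oxidative homocoupling of a terminal alkyne cannot give regioisomers, which is the advantage of making the future biaryl bond at this stage.

**6 from 5.** The O–CH3 bond of 6 is cut to the furan-3(2H)-one 5. The forward step must methylate the enolate of 5 on oxygen, not on carbon, and this is the only mode that gains furan aromaticity.

**5 from 3.** The ring O–C bond at the chain-bearing carbon of 5 is cut to the alpha'-hydroxy ynone 4, carried as its acetate 3. This places the oxygen that becomes the methoxy group on the former ketone carbon and the chain on the former alkyne terminus. The result is the 2,4-substitution pattern that direct substitution of a simple 3-alkoxyfuran would not give. The forward step needs a 5-endo-dig oxa-Michael closure.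

**3 from 1 and 2.** The acyl–alkynyl bond is cut to methyl pent-4-ynoate 1 and acetoxyacetyl chloride 2. An acylation catalysed by PdCl2(PPh3)2 and CuI is preferred to an acetylide addition because the ester of 1 would not tolerate a strong base.

## Roads not taken

Alternative 1: The cut is at the two CH2–CO2H bonds. 3,3'-Dimethoxy-2,2'-bis(methoxymethoxy)-5,5'-divinylbiphenyl A1 would be reduced at a cathode under carbon dioxide A2 in the presence of a proton donor. Carboxylation at both terminal alkene carbons would give 3,3'-[5,5'-dimethoxy-6,6'-bis(methoxymethoxy)biphenyl-3,3'-diyl]dipropanoic acid A3. Mild acid would then remove the two acetals of A3 and give 15.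
- Merits: the biaryl is taken ready-made, the acid carbon comes from A2, and no carbon has to be removed later. A1 should be about three steps from a commercial phenolic aldehyde, so this road is clearly shorter than the chosen one.
- Weak points: the vinyl groups of A1 are para to an alkoxy group, so A1 is hard to reduce and its reduction competes with that of A2. Dicarboxylation to arylsuccinic acids, simple hydrogenation to ethyl groups and radical-anion dimerisation are the usual side paths. Both ends of one molecule must follow the same path, or A3 arrives mixed with very similar acids.
- Comparison: this road wins on step count and atom economy. The chosen plan sets against it closed-shell thermal bond formations with no competing reduction manifolds, and ordinary glassware. Both roads rest on a key step that is untested for the substrate.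

Alternative 2: The cut is at the bond between each benzylic carbon and the next chain carbon. 3,3'-Dimethoxy-5,5'-dimethylbiphenyl-2,2'-diol A4 would be oxidised with Ag2O A5 to the bis(para-quinone methide) 5,5'-dimethoxy-3,3'-dimethylidene-1,1'-bi(cyclohexa-1,4-dien-1-yl)-6,6'-dione A6. The anion of dimethyl malonate A7 would add to both exocyclic carbons of A6 and give tetramethyl 2,2'-[(6,6'-dihydroxy-5,5'-dimethoxybiphenyl-3,3'-diyl)dimethanediyl]dimalonate A8. Hydrolysis of A8 and decarboxylation of the malonic acids would finish the synthesis.
- Merits: very short, no protecting groups, and the final decarboxylation of a malonic acid is far easier than the aryl decarboxylation of the chosen plan.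
- Weak points: A6 has unsubstituted exocyclic carbons and no bulky ortho groups, so it should be short-lived, adding phenols and water and oligomerising. A4 is a 2,2'-biphenol, so the first quinone methide forms beside a still-free phenol on the other ring, and A5 can also drive A4 toward dibenzofuran-type or further coupled products. The anion of A7 is basic enough to deprotonate the phenols and change the oxidation chemistry.
- Comparison: this road is better in length. The chosen plan has isolable intermediates at every stage and unveils the phenols in an acid step with no oxidant present.

Alternative 3: The cut is at the two C5–CH2 bonds. Heating 2,2'-bis(allyloxy)-3,3'-dimethoxybiphenyl A9 would move each allyl group by a (3,3) shift to a blocked ortho carbon and by a second (3,3) shift to C5. The product would be 5,5'-diallyl-3,3'-dimethoxybiphenyl-2,2'-diol A10.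
- Merits: reagent-free, well-understood pericyclic chemistry. A9 has both ortho positions blocked, so the para product is the expected one. Each step is better precedented than the key step of the chosen plan.
- Weak points: A10 is the ortho–ortho oxidative dimer of eugenol A11, and A11 is a commodity chemical, so the key step makes something that is accessible more directly. The allyl groups of A10 have the right carbon count but the wrong oxidation level. Turning CH2CH=CH2 into CH2CH2CO2H needs protection of the phenols, anti-Markovnikov hydration and two oxidations, all on electron-rich rings.
- Comparison: the overall length is similar to, or somewhat shorter than, the chosen route, and its individual reactions are safer. The chosen plan carries the chain at the ester oxidation level from the first step and needs no oxidation after the rings exist.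

Key step: step 5

Assumption: compounds 1, 2 and 7 are taken as purchased; ring positions of the biphenyls are numbered as in the target, with C1 as the biaryl carbon.

## Route

Step 1
Reactants: 1 methyl pent-4-ynoate; 2 acetoxyacetyl chloride
Product: 3 methyl 7-acetoxy-6-oxohept-4-ynoate
Conditions: PdCl2(PPh3)2 (2 mol%), CuI (4 mol%), Et3N (1.05 equiv), THF, 0 °C to rt
Reagents that add atoms: none
Why: Acyl Sonogashira coupling: the acid chloride adds to zerovalent palladium and the copper acetylide of 1 transmetalates, so the ynone forms without a strong base that would enolise the ester; the amine is held near one equivalent to limit ketene formation from 2.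

Step 2
Reactants: 3 methyl 7-acetoxy-6-oxohept-4-ynoate
Product: 5 methyl 3-(4-oxo-4,5-dihydrofuran-2-yl)propanoate, via hydroxy ynone 4 (not isolated)
Conditions: K2CO3 (0.3 equiv), MeOH, 0 °C to rt; AcOH quench
Reagents that add atoms: none
Why: Carbonate-catalysed methanolysis removes the acetyl group as methyl acetate, and the freed alpha'-hydroxy ynone closes by 5-endo-dig oxa-Michael addition to the ynone beta carbon, the established route to furan-3(2H)-ones; the product is neutralised and carried on at once because its ring CH2 between oxygen and carbonyl is prone to aldol self-condensation.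

Step 3
Reactants: 5 methyl 3-(4-oxo-4,5-dihydrofuran-2-yl)propanoate
Product: 6 methyl 3-(4-methoxyfuran-2-yl)propanoate
Conditions: Me2SO4 (1.2 equiv), K2CO3, DMF, 0 °C to rt; chromatography on Et3N-deactivated silica
Reagents that add atoms: dimethyl sulfate, COS(=O)(=O)OC
Why: O-Alkylation of an enolate: deprotonation of the ring CH2 gives an aromatic furan-3-olate, and a hard methylating agent in a polar aprotic solvent alkylates it on oxygen, as in the O-methylation of benzofuran-3(2H)-ones and the O-silylation of furan-3(2H)-ones; only O-alkylation gains the furan aromaticity.

Step 4
Reactants: 7 methyl propiolate (2.0 equiv)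
Product: 8 dimethyl hexa-2,4-diynedioate
Conditions: CuCl (10 mol%), TMEDA (10 mol%), O2 (1 atm), acetone, rt
Reagents that add atoms: none
Why: Glaser–Hay oxidative homocoupling: two molecules of the terminal alkyne 7 are joined at their sp carbons through copper acetylides with O2 as terminal oxidant, and the amine is kept catalytic and copper-bound so that it does not add to the propiolate; the diyne is kept cold and used in solution because conjugated diynes can decompose on storage.

Step 5
Reactants: 6 methyl 3-(4-methoxyfuran-2-yl)propanoate (2.3 equiv); 8 dimethyl hexa-2,4-diynedioate
Product: 11 dimethyl 6,6'-dihydroxy-5,5'-dimethoxy-3,3'-bis(3-methoxy-3-oxopropyl)biphenyl-2,2'-dicarboxylate, via mono-oxanorbornadiene 9 (not isolated), via bis-oxanorbornadiene 10 (not isolated)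
Conditions: toluene, rt to 60 °C; then CF3CO2H (0.5 equiv, anhydrous), CH2Cl2, 0 °C to rt
Reagents that add atoms: none
Why: Proposed new method: furan 6 should act as an electron-rich diene through its two alpha carbons and each ynoate unit of 8 as dienophile in a thermal (4+2) cycloaddition whose bond formation is concerted but leads at the unsubstituted furan carbon next to OMe; the untested element is the use of both triple bonds of a diynedioate, and the closest known reaction type is the Diels–Alder reaction of 3-alkoxyfurans with acetylenic esters followed by acid-promoted isomerisation of the 7-oxanorbornadienes to phenols. Each benzene ring is closed by an intermolecular (4+2) annulation that forms C1–C2 and C5–C6, giving first 9 and then 10. Acid then protonates the bridging oxygen and ionises its bond to the chain-bearing bridgehead, because only that cation is tertiary and conjugated through the enol ether to the methoxy oxygen; the oxygen stays on the hydrogen-bearing bridgehead and loss of that proton aromatises the ring with the hydroxyl next to OMe. The step needs the nucleophilic furan carbon beside OMe to bond to the inner diyne carbon, which is beta to its own ester, and the largest HOMO coefficient of a 3-alkoxyfuran and the largest LUMO coefficient of an ynoate favour this pairing, although the second ynoate also activates the ester-bearing carbon in a vinylogous sense. The bridgehead stereocentres of 9 and 10 are transient and vanish on aromatisation, so every diastereomer converges on 11 and no stereocontrol is required. Both cycloadditions are completed under neutral conditions before acid is added, so that no free phenol meets an unreacted ynoate, and the acid is anhydrous and cold so that the enol ethers are not hydrolysed and the hindered ring esters do not lactonise onto the new phenols.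

Step 6
Reactants: 11 dimethyl 6,6'-dihydroxy-5,5'-dimethoxy-3,3'-bis(3-methoxy-3-oxopropyl)biphenyl-2,2'-dicarboxylate
Product: 12 dimethyl 6,6'-bis(benzyloxy)-5,5'-dimethoxy-3,3'-bis(3-methoxy-3-oxopropyl)biphenyl-2,2'-dicarboxylate
Conditions: BnBr (2.5 equiv), K2CO3, DMF, rt to 50 °C
Reagents that add atoms: benzyl bromide, BrCc1ccccc1
Why: Williamson etherification of the two phenols; capping them prevents lactonisation onto the neighbouring ring carboxyl once the ring esters are cleaved, and carbonate is too weak a base to start a Dieckmann closure between chain and ring esters.

Step 7
Reactants: 12 dimethyl 6,6'-bis(benzyloxy)-5,5'-dimethoxy-3,3'-bis(3-methoxy-3-oxopropyl)biphenyl-2,2'-dicarboxylate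
Product: 13 6,6'-bis(benzyloxy)-3,3'-bis(2-carboxyethyl)-5,5'-dimethoxybiphenyl-2,2'-dicarboxylic acid
Conditions: KOH (excess), DMSO/H2O (4:1), rt, then 100 °C; aq. HCl to pH 2 at 0 °C
Reagents that add atoms: potassium hydroxide, [K+].[OH-]
Why: Saponification: the unhindered chain esters cleave at room temperature, which removes the enolisable ester before heating and so avoids Dieckmann closure, and the di-ortho-substituted ring esters then yield to hot hydroxide in aqueous DMSO, a medium used for hindered benzoates.

Step 8
Reactants: 13 6,6'-bis(benzyloxy)-3,3'-bis(2-carboxyethyl)-5,5'-dimethoxybiphenyl-2,2'-dicarboxylic acid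
Product: 14 3,3'-[6,6'-bis(benzyloxy)-5,5'-dimethoxybiphenyl-3,3'-diyl]dipropanoic acid
Conditions: Ag2CO3 (20 mol%), AcOH (10 mol%), DMSO, 120 °C
Reagents that add atoms: none
Why: Silver-catalysed protodecarboxylation of ortho-substituted benzoic acids: the flanking aryl and alkyl groups twist the carboxylate out of conjugation and favour extrusion from the silver carboxylate to an arylsilver species, which is protonated by the acids present; aliphatic acids do not decarboxylate without an oxidant and the benzyl ethers block lactonisation.

Step 9
Reactants: 14 3,3'-[6,6'-bis(benzyloxy)-5,5'-dimethoxybiphenyl-3,3'-diyl]dipropanoic acid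
Product: 15 3,3'-(6,6'-dihydroxy-5,5'-dimethoxybiphenyl-3,3'-diyl)dipropanoic acid
Conditions: H2 (1 atm), 10% Pd/C, THF, rt
Reagents that add atoms: none
Why: Hydrogenolysis of the two benzyl aryl ethers over palladium on carbon; nothing else in 14 is reducible, so the biphenol diacid is released under neutral conditions.

## Compound list

1 | methyl pent-4-ynoate | C#CCCC(=O)OC | starting material
2 | acetoxyacetyl chloride (2-chloro-2-oxoethyl acetate) | CC(=O)OCC(Cl)=O | starting material
3 | methyl 7-acetoxy-6-oxohept-4-ynoate | COC(=O)CCC#CC(=O)COC(C)=O | intermediate
4 | methyl 7-hydroxy-6-oxohept-4-ynoate (hydroxy ynone, not isolated) | COC(=O)CCC#CC(=O)CO | intermediate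
5 | methyl 3-(4-oxo-4,5-dihydrofuran-2-yl)propanoate | COC(=O)CCC1=CC(=O)CO1 | intermediate
6 | methyl 3-(4-methoxyfuran-2-yl)propanoate | COC(=O)CCc1cc(OC)co1 | intermediate
7 | methyl propiolate | C#CC(=O)OC | starting material
8 | dimethyl hexa-2,4-diynedioate | COC(=O)C#CC#CC(=O)OC | intermediate
9 | methyl 5-methoxy-3-(3-methoxy-3-oxoprop-1-yn-1-yl)-1-(3-methoxy-3-oxopropyl)-7-oxabicyclo[2.2.1]hepta-2,5-diene-2-carboxylate (racemic, not isolated) | COC(=O)CCC12OC(C(OC)=C1)C(C#CC(=O)OC)=C2C(=O)OC | intermediate
10 | dimethyl 5,5'-dimethoxy-1,1'-bis(3-methoxy-3-oxopropyl)-7,7'-dioxa-3,3'-bi(bicyclo[2.2.1]hepta-2,5-diene)-2,2'-dicarboxylate (mixture of diastereomers, bridgehead configuration not controlled, not isolated) | COC(=O)CCC12OC(C(OC)=C1)C(=C2C(=O)OC)C1=C(C(=O)OC)C2(CCC(=O)OC)OC1C(OC)=C2 | intermediate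
11 | dimethyl 6,6'-dihydroxy-5,5'-dimethoxy-3,3'-bis(3-methoxy-3-oxopropyl)biphenyl-2,2'-dicarboxylate | COC(=O)CCc1cc(OC)c(O)c(-c2c(O)c(OC)cc(CCC(=O)OC)c2C(=O)OC)c1C(=O)OC | intermediate
12 | dimethyl 6,6'-bis(benzyloxy)-5,5'-dimethoxy-3,3'-bis(3-methoxy-3-oxopropyl)biphenyl-2,2'-dicarboxylate | COC(=O)CCc1cc(OC)c(OCc2ccccc2)c(-c2c(OCc3ccccc3)c(OC)cc(CCC(=O)OC)c2C(=O)OC)c1C(=O)OC | intermediate
13 | 6,6'-bis(benzyloxy)-3,3'-bis(2-carboxyethyl)-5,5'-dimethoxybiphenyl-2,2'-dicarboxylic acid | OC(=O)CCc1cc(OC)c(OCc2ccccc2)c(-c2c(OCc3ccccc3)c(OC)cc(CCC(=O)O)c2C(=O)O)c1C(=O)O | intermediate
14 | 3,3'-[6,6'-bis(benzyloxy)-5,5'-dimethoxybiphenyl-3,3'-diyl]dipropanoic acid | OC(=O)CCc1cc(OC)c(OCc2ccccc2)c(-c2cc(CCC(=O)O)cc(OC)c2OCc2ccccc2)c1 | intermediate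
15 | 3,3'-(6,6'-dihydroxy-5,5'-dimethoxybiphenyl-3,3'-diyl)dipropanoic acid | COc1cc(CCC(=O)O)cc(-c2cc(CCC(=O)O)cc(OC)c2O)c1O | target

## Step count and risks

Total step count: 9. Longest linear sequence: 8 steps (steps 1, 2, 3, 5, 6, 7, 8, 9); step 4 is a one-step branch.

**Step 5 (key step, proposed new method).** Several processes can divert it:
- Reversed regiochemistry in one or both cycloadditions, because the ester-bearing alkyne carbon is also activated through the second ynoate.
- Stalling after the first cycloaddition, or addition of the second furan to the strained, ester-bearing double bond of 9 instead of the remaining triple bond.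
- Conjugate addition of the furan without ring closure.
- Premature bridge opening, after which the new phenol adds to the neighbouring ynoate.
- Enol ether hydrolysis, or lactonisation between the rings, during the acid treatment.

Fallback with known chemistry, setting out from 6 and 7 and returning at 12. A single Diels–Alder reaction of 6 with methyl propiolate 7 gives methyl 5-methoxy-1-(3-methoxy-3-oxopropyl)-7-oxabicyclo[2.2.1]hepta-2,5-diene-2-carboxylate F1. The same acid treatment opens it to methyl 5-hydroxy-4-methoxy-2-(3-methoxy-3-oxopropyl)benzoate F2. Iodination ortho to the hydroxyl (N-iodosuccinimide, cat. CF3CO2H, MeCN), the position halogenated in related 3-hydroxy-4-methoxybenzoyl compounds, gives methyl 3-hydroxy-2-iodo-4-methoxy-6-(3-methoxy-3-oxopropyl)benzoate F3. Benzylation (BnBr, K2CO3, DMF) gives methyl 3-(benzyloxy)-2-iodo-4-methoxy-6-(3-methoxy-3-oxopropyl)benzoate F4. Ullmann homocoupling (Cu powder, DMF, 130 °C), which is favoured by the ortho ester, then forms the biaryl bond and delivers 12.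

**Step 3.** Methylation on the ring carbon instead of oxygen, base-induced self-condensation of the furanone, or decomposition of the electron-rich furan on acidic silica or in air could lower the return. Fallback from 5 to 6: Me3OBF4 in CH2Cl2 alkylates the carbonyl oxygen of the neutral vinylogous ester, where C-alkylation is not possible, to give methyl[5-(3-methoxy-3-oxopropyl)furan-3(2H)-ylidene]oxonium tetrafluoroborate F5. iPr2NEt then removes a proton from the ring CH2 of this salt and gives 6.

**Step 7.** Attack of hydroxide at the carbonyl of the ring esters is slowed by the two ortho substituents, so hydrolysis may stop at the ring diester. More forcing conditions invite Dieckmann-type closure or ether cleavage. Fallback from 12 to 13: cleavage at the alkyl–oxygen bond with LiI in refluxing pyridine (SN2 at the methyl group, indifferent to hindrance at the carbonyl), followed by aqueous HCl. The iodomethane set free is taken up by the solvent as 1-methylpyridinium iodide. No new isolated compound arises.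

**Step 8.** Extrusion from the silver carboxylate may be slow because neither ortho group is a heteroatom, and prolonged heating could erode the benzyl ethers. A change of catalyst to Cu2O/1,10-phenanthroline in NMP/quinoline at 170 °C would be tried first. Fallback that changes the approach, from 13 to 15: ipso-iododecarboxylation (I2, K3PO4, MeCN, 100–120 °C), which is favoured at a carbon para to a methoxy group, gives 3,3'-[6,6'-bis(benzyloxy)-2,2'-diiodo-5,5'-dimethoxybiphenyl-3,3'-diyl]dipropanoic acid F6. Hydrogenation (H2, 10% Pd/C, Et3N, THF/MeOH) then removes both iodides and both benzyl groups in one operation and gives 15 without passing through 14.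

## Further compounds

F1 | step 5 | methyl 5-methoxy-1-(3-methoxy-3-oxopropyl)-7-oxabicyclo[2.2.1]hepta-2,5-diene-2-carboxylate (racemic, not isolated) | COC(=O)CCC12OC(C(OC)=C1)C=C2C(=O)OC
F2 | step 5 | methyl 5-hydroxy-4-methoxy-2-(3-methoxy-3-oxopropyl)benzoate | COC(=O)CCc1cc(OC)c(O)cc1C(=O)OC
F3 | step 5 | methyl 3-hydroxy-2-iodo-4-methoxy-6-(3-methoxy-3-oxopropyl)benzoate | COC(=O)CCc1cc(OC)c(O)c(I)c1C(=O)OC
F4 | step 5 | methyl 3-(benzyloxy)-2-iodo-4-methoxy-6-(3-methoxy-3-oxopropyl)benzoate | COC(=O)CCc1cc(OC)c(OCc2ccccc2)c(I)c1C(=O)OC
F5 | step 3 | methyl[5-(3-methoxy-3-oxopropyl)furan-3(2H)-ylidene]oxonium tetrafluoroborate | COC(=O)CCC1=CC(=[O+]C)CO1.F[B-](F)(F)F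
F0 | step 7 | none | none
F6 | step 8 | 3,3'-[6,6'-bis(benzyloxy)-2,2'-diiodo-5,5'-dimethoxybiphenyl-3,3'-diyl]dipropanoic acid | OC(=O)CCc1cc(OC)c(OCc2ccccc2)c(-c2c(OCc3ccccc3)c(OC)cc(CCC(=O)O)c2I)c1I
A1 | alternative 1 | 3,3'-dimethoxy-2,2'-bis(methoxymethoxy)-5,5'-divinylbiphenyl | C=Cc1cc(OC)c(OCOC)c(-c2cc(C=C)cc(OC)c2OCOC)c1
A2 | alternative 1 | carbon dioxide | O=C=O
A3 | alternative 1 | 3,3'-[5,5'-dimethoxy-6,6'-bis(methoxymethoxy)biphenyl-3,3'-diyl]dipropanoic acid | COCOc1c(OC)cc(CCC(=O)O)cc1-c1cc(CCC(=O)O)cc(OC)c1OCOC
A4 | alternative 2 | 3,3'-dimethoxy-5,5'-dimethylbiphenyl-2,2'-diol | COc1cc(C)cc(-c2cc(C)cc(OC)c2O)c1O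
A5 | alternative 2 | disilver oxide (Ag2O) | [Ag+].[Ag+].[O-2]
A6 | alternative 2 | 5,5'-dimethoxy-3,3'-dimethylidene-1,1'-bi(cyclohexa-1,4-dien-1-yl)-6,6'-dione (bis(para-quinone methide)) | C=C1C=C(OC)C(=O)C(C2=CC(=C)C=C(OC)C2=O)=C1
A7 | alternative 2 | dimethyl malonate | COC(=O)CC(=O)OC
A8 | alternative 2 | tetramethyl 2,2'-[(6,6'-dihydroxy-5,5'-dimethoxybiphenyl-3,3'-diyl)dimethanediyl]dimalonate | COC(=O)C(Cc1cc(OC)c(O)c(-c2cc(CC(C(=O)OC)C(=O)OC)cc(OC)c2O)c1)C(=O)OC
A9 | alternative 3 | 2,2'-bis(allyloxy)-3,3'-dimethoxybiphenyl | C=CCOc1c(OC)cccc1-c1cccc(OC)c1OCC=C
A10 | alternative 3 | 5,5'-diallyl-3,3'-dimethoxybiphenyl-2,2'-diol | C=CCc1cc(OC)c(O)c(-c2cc(CC=C)cc(OC)c2O)c1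
A11 | alternative 3 | eugenol (4-allyl-2-methoxyphenol) | C=CCc1ccc(O)c(OC)c1
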